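## Analysis of the target

1. Target 25 is the (Z)-4-hydroxycinnamate (cis-p-coumarate) of a humulane-type alcohol. Apart from the phenol ring it holds a single ring, an eleven-membered carbocycle.
2. Ring atoms are numbered along the SMILES string: C1 (olefinic, CH3), C2 (=CH), C3 (CH2), C4 (C(CH3)2), C5 (CH2), C6 (CH–O), C7 (CH2), C8 (olefinic, CH3), C9 (=CH), C10 and C11 (CH2, C11 bonded to C1). Plain numbers stand for compounds.
3. C1=C2 and C8=C9 are both trisubstituted and E and form a 1,5-diene through C10–C11. C6 is the only stereocentre and is (S).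
4. C6 lies between two CH2 groups, so no neighbouring stereocentre or polar group can direct its formation. A ketone at C6 would offer a reagent two flanks that differ only at the β-carbon.
5. The sensitive parts are the Z-enoate conjugated to a free phenol (it isomerises with light, nucleophiles or phenoxide formation) and the medium-ring 1,5-diene (it undergoes transannular cyclisation with acid).
6. The synthesis is hard for three reasons. The ring is of medium size. An E olefin cannot sit in the small ring of a fused bicyclic precursor, so a transannular bond from C6 always leaves C8=C9 or C1=C2 in a ring too small for it. The quaternary C4 makes both C3 and C5 neopentyl positions.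
7. The plan is built on the run C8(sp2)–C7H2–C6H(O)–C5H2–C4(quaternary). An sp2 carbon, a CH2, a carbinol and an alkyl group in this order can be read as an alkenyl electrophile (C8), a vinyl group on boron (C7=C6) and a group that migrates from boron to carbon (C5).

## Retrosynthetic reasoning

**Side chain, Cα=Cβ of the coumarate (25 ⇒ 24 ⇒ 22 + 23).** The labile Z olefin is made last, so that it never meets palladium, zirconium or strong nucleophiles. The olefin bond is cut rather than the ester C–O bond, because activating a preformed Z-acid invites isomerisation. The forward olefination of 23 with phosphonate 22 has to be Z-selective under kinetic control. The final deprotection of 24 must not build up phenoxide.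

**Phosphonate ester (22 ⇒ 20 + 21; 20 ⇒ 18 + 19).** The C–P bond and the acyl C–O bond are cut. Acylation of 18 does not touch the C6–O bond, so the configuration is kept. Both 19 and 21 are bought.

**Key disconnection, C5–C6 and C7–C8 together (18 ⇒ 17 ⇒ 16 ⇒ 14 + 15).**
- The C6–O bond is traced back to a C6–B bond (17).
- The two ring bonds that flank the C6–C7 unit are then cut at once, which takes C6 and C7 out of the ring as the vinyl group of 15.
- What remains is 14, an open nine-carbon chain (C5 to C8 by way of C4, C3, C2, C1, C11, C10, C9) with boron on C5 and bromine on C8.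
- The cut is made here because it is the only place where ring closure, two C–C bonds and the stereocentre can fall into one catalyst-controlled event.
- Precursor 14 is achiral and acyclic, and both E olefins are already in place.
- The forward reaction has to stitch the vinyl group between the chain ends, with C5 moving from boron to C6 and C8 bonding to C7, on one face of the vinyl group.

**C11–C1 (14 ⇒ 8 + 12 by way of 13).** The chain is cut at the sp2–sp3 bond of the C1=C2 olefin into two fragments that each carry one preformed E-haloalkene. The forward coupling has to use the C–I bond of 8 and leave the C–Br bond of 12 and 13 alone. This gives convergence, and isomers are removed on small molecules.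

**C1–I, C5–B, C5–O and C2–C3 (8 ⇒ 7 ⇒ 6 ⇒ 5 ⇒ 4 ⇒ 3 ⇒ 1 + 2).** The E-iodoalkene comes from syn-hydrometallation of the methylalkyne 6. The boronate comes from iodide 4 through 5, and 4 comes from alcohol 3. In 3 the neopentyl C2–C3 bond is cut. The strained ether 1 already holds C3, C4 with both methyl groups, and C5, and its ring strain pays for substitution at a neopentyl carbon by 2.

**C8–Br (12 ⇒ 11 ⇒ 10 ⇒ 9).** The same hydrometallation logic on 9 places bromine on C8, trans to C10. The hydroxyl group then becomes the iodide needed for 13.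

## Alternatives that were turned down

**Alternative 1:** ring-closing metathesis across C8=C9, the textbook closure.
- *Forward step:* triene A1, a methallyl carbinol made by an asymmetric methallylation, is treated with a ruthenium or molybdenum alkylidene to give 18.
- *Why turned down:*
  - The step would have to make a trisubstituted olefin inside a strained eleven-membered ring under reversible conditions, where ring strain moves the equilibrium towards dimers and oligomers.
  - Nothing in A1 biases the new olefin towards E.
  - The stereocentre needs a separate asymmetric step, so the key step would build the ring and nothing else.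

**Alternative 2:** closure of C6–C7 by alkylation of a masked acyl anion.
- *Forward step:* the protected cyanohydrin A2, with an allylic chloride at C7, is deprotonated and closed at high dilution. Unmasking gives ketone A3, and enantioselective reduction gives 18.
- *Why turned down:*
  - The ring closure is sound, but it moves the whole stereochemical problem to A3. Its carbonyl group lies between C5H2 and C7H2, so a chiral hydride reagent finds no clear large and small side.
  - A3 is a β,γ-unsaturated ketone that can slip into conjugation under the basic unmasking.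
  - Protecting, unmasking and reducing add steps that build nothing.

**Alternative 3:** strain-release closure of C2–C3.
- *Forward step:* the tertiary cyclobutanol A4 holds C3–C6 as a 3,3-dimethylcyclobutane. Its palladium alkoxide undergoes β-carbon elimination to a neopentyl palladium species that has no β-hydrogen, because C4 is quaternary. This couples with the alkenyl iodide at C2 to give A3.
- *Why turned down:*
  - The driving force and the fit to C4 are attractive, but the carbinol carbon becomes the ketone of A3, so the same unsolved reduction follows.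
  - A4 itself needs an allyl metal to add to a cyclobutanone through its CH2 terminus, whereas such reagents react through the substituted terminus (C9).

Key step: step 8

Assumption (remark on the chemistry): the ligand antipode named in step 8 is taken to give (S)-17 in the ring-closing mode. If the sense is the opposite, the mirror-image ligand, also an article of commerce, is used and nothing else changes.

## Steps

**Step 1**
Reactants: 1 3,3-dimethyloxetane; 2 1-propynyllithium
Product: 3 2,2-dimethylhex-4-yn-1-ol
Conditions: BF3·OEt2 (1.2 equiv), THF, −78 °C; H2O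
Reagents that add atoms: none
Why: Lewis-acid-assisted SN2 opening of an oxetane by a lithium acetylide, in which the strain of the activated ring makes up for the neopentyl position of the attacked CH2; the step forms C2–C3 and delivers C3, C4 with both methyl groups and C5 at once, and no stereocentre arises.

**Step 2**
Reactants: 3 2,2-dimethylhex-4-yn-1-ol
Product: 4 6-iodo-5,5-dimethylhex-2-yne
Conditions: PPh3, imidazole, I2, toluene, 80 °C
Reagents that add atoms: iodine, I-I
Why: Appel-type iodination; the alkoxyphosphonium salt of a neopentyl alcohol needs heat for displacement by iodide but has no β-hydrogen to lose, and the internal alkyne should be inert.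

**Step 3**
Reactants: 4 6-iodo-5,5-dimethylhex-2-yne
Product: 6 2-(2,2-dimethylhex-4-yn-1-yl)-4,4,5,5-tetramethyl-1,3,2-dioxaborolane, via alkyllithium 5 (not isolated)
Conditions: t-BuLi (2.1 equiv), Et2O/pentane, −78 °C; then 2-isopropoxy-4,4,5,5-tetramethyl-1,3,2-dioxaborolane, −78 °C to rt; H2O
Reagents that add atoms: 2-isopropoxy-4,4,5,5-tetramethyl-1,3,2-dioxaborolane, CC(C)OB1OC(C)(C)C(C)(C)O1; tert-butyllithium, [Li]C(C)(C)C (lithium of 5 only)
Why: Lithium–iodine exchange on a primary iodide is faster at −78 °C than propargylic deprotonation or carbolithiation of the alkyne; the alkyllithium adds to the borate ester and loss of isopropoxide gives the pinacol boronate.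

**Step 4**
Reactants: 6 2-(2,2-dimethylhex-4-yn-1-yl)-4,4,5,5-tetramethyl-1,3,2-dioxaborolane
Product: 8 2-[(4E)-5-iodo-2,2-dimethylhex-4-en-1-yl]-4,4,5,5-tetramethyl-1,3,2-dioxaborolane, via alkenylzirconocene 7 (not isolated)
Conditions: Cp2Zr(H)Cl (1.5 equiv), THF, rt to 40 °C; then I2, THF, −78 to 0 °C
Reagents that add atoms: iodine, I-I; Cp2Zr(H)Cl, [H][Zr](Cl)(C1C=CC=C1)C1C=CC=C1 (zirconium, chlorine and cyclopentadienyl groups of 7 only)
Why: Syn-hydrozirconation followed by iodinolysis with retention; the excess hydride lets the regioisomers equilibrate towards zirconium on the methyl-bearing C1, away from the β-branched chain, so that iodine ends trans to C3 (E). Alkyl pinacol boronates are inert to the reagent.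

**Step 5**
Reactants: 9 pent-3-yn-1-ol
Product: 11 (3E)-4-bromopent-3-en-1-ol, via bis-zirconocene adduct 10 (not isolated)
Conditions: Cp2Zr(H)Cl (2.5 equiv), THF, 0 to 40 °C; then NBS, −78 to 0 °C; H2O
Reagents that add atoms: N-bromosuccinimide, O=C1CCC(=O)N1Br; Cp2Zr(H)Cl, [H][Zr](Cl)(C1C=CC=C1)C1C=CC=C1 (zirconium, chlorine and cyclopentadienyl groups of 10 only)
Why: The first equivalent forms the zirconium alkoxide and the second adds syn across the alkyne, with equilibration towards zirconium on the methyl-bearing C8; brominolysis with retention puts bromine trans to C10 (E). A minor regioisomer can be removed at this small-molecule stage.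

**Step 6**
Reactants: 11 (3E)-4-bromopent-3-en-1-ol
Product: 12 (2E)-2-bromo-5-iodopent-2-ene
Conditions: PPh3, imidazole, I2, CH2Cl2, 0 °C to rt, dark
Reagents that add atoms: iodine, I-I
Why: Appel iodination of an unhindered primary alcohol; the alkenyl bromide takes no part and keeps its geometry.

**Step 7**
Reactants: 12 (2E)-2-bromo-5-iodopent-2-ene; 8 2-[(4E)-5-iodo-2,2-dimethylhex-4-en-1-yl]-4,4,5,5-tetramethyl-1,3,2-dioxaborolane
Product: 14 2-[(4E,8E)-9-bromo-2,2,5-trimethyldeca-4,8-dien-1-yl]-4,4,5,5-tetramethyl-1,3,2-dioxaborolane, via alkylzinc iodide 13 (not isolated)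
Conditions: 12, Zn dust, LiCl, THF, 25 °C; then 8, PdCl2(dppf) (3 mol%), THF, rt
Reagents that add atoms: zinc, [Zn] (zinc of 13 only)
Why: Zinc inserts into the alkyl C–I bond only, and the Negishi coupling forms C11–C1 with retention at C1=C2. Zerovalent palladium should take the alkenyl C–I bond of 8 well before the equally hindered alkenyl C–Br bond, and without base the alkyl boronate does not transmetallate.

**Step 8**
Reactants: 14 2-[(4E,8E)-9-bromo-2,2,5-trimethyldeca-4,8-dien-1-yl]-4,4,5,5-tetramethyl-1,3,2-dioxaborolane; 15 vinylmagnesium bromide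
Product: 18 (1S,3E,7E)-3,7,10,10-tetramethylcycloundeca-3,7-dien-1-ol, via ate complex 16 (not isolated), via macrocyclic boronate 17 (not isolated)
Conditions: 15 (1.05 equiv), NaOTf (3 equiv), THF/DMSO, 0 °C to rt; slow addition (syringe pump) to Pd(OAc)2 (10 mol%), (S,S)-1,1'-bis[bis(4-methoxy-3,5-dimethylphenyl)phosphino]-2,2'-bis[(R)-α-(dimethylamino)benzyl]ferrocene (a MandyPhos ligand, 12 mol%), THF, 60 °C, final 2 mM; then 3 M NaOH, 30% H2O2, 0 °C to rt
Reagents that add atoms: hydrogen peroxide, OO
Why: Proposed new method: this is the ring-closing, formal [9+2] version of the palladium-catalysed enantioselective conjunctive cross-coupling, whose closest known type is the open-chain three-component union of an alkyl pinacol boronate, a vinyl metal and an alkenyl bromide or triflate under this catalyst, with palladium-mediated sp2–sp3 macrocyclisations as the second point of reference. 15 adds to the boron of 14 to give ate complex 16, zerovalent palladium inserts into the C8–Br bond with retention, NaOTf takes up bromide, and the cationic divalent alkenylpalladium binds the vinyl group at the other end of the same chain. Binding triggers the 1,2-metallate shift, in which C5 migrates from boron to C6 anti to palladium while palladium takes C7, and this gives a twelve-membered palladacycle (Pd, C7, C6, C5, C4, C3, C2, C1, C11, C10, C9, C8). Reductive elimination forms C7–C8 and closes the eleven-membered ring with both new bonds endocyclic to give 17, and oxidation of the C–B bond with retention gives 18. C6, the only new stereocentre, is set by the chiral bisphosphine, which selects the face of the vinyl group that palladium binds, and the anti shift passes this choice on to carbon with no substrate stereocentre to interfere. The E geometry at C8=C9 is carried over from 14 because oxidative addition and reductive elimination are stereoretentive, and C1=C2 is a spectator. The step needs ring closure to beat chain growth, which slow addition, the gem-dimethyl group at C4 next to boron and the two rigid E olefins should favour, and it needs the metallate shift to beat direct vinyl transfer and β-hydride loss, which is the known bias of this wide-bite-angle ligand with pinacol ate complexes.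

**Step 9**
Reactants: 18 (1S,3E,7E)-3,7,10,10-tetramethylcycloundeca-3,7-dien-1-ol; 19 bromoacetyl bromide
Product: 20 (1S,3E,7E)-3,7,10,10-tetramethylcycloundeca-3,7-dien-1-yl 2-bromoacetate
Conditions: pyridine, CH2Cl2, 0 °C
Reagents that add atoms: none
Why: O-acylation with an acyl bromide; the C6–O bond is not touched, so the configuration is kept, and pyridine takes up HBr before it can start a transannular cyclisation of the diene.

**Step 10**
Reactants: 20 (1S,3E,7E)-3,7,10,10-tetramethylcycloundeca-3,7-dien-1-yl 2-bromoacetate; 21 diphenyl phosphite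
Product: 22 (1S,3E,7E)-3,7,10,10-tetramethylcycloundeca-3,7-dien-1-yl 2-(diphenoxyphosphoryl)acetate
Conditions: Et3N, CH2Cl2, 0 °C to rt
Reagents that add atoms: none
Why: Michaelis–Becker reaction; the phosphite anion displaces the activated primary bromide, which is the standard access to diaryl phosphonoacetates.

**Step 11**
Reactants: 22 (1S,3E,7E)-3,7,10,10-tetramethylcycloundeca-3,7-dien-1-yl 2-(diphenoxyphosphoryl)acetate; 23 4-[(tert-butyldimethylsilyl)oxy]benzaldehyde
Product: 24 (1S,3E,7E)-3,7,10,10-tetramethylcycloundeca-3,7-dien-1-yl (2Z)-3-{4-[(tert-butyldimethylsilyl)oxy]phenyl}prop-2-enoate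
Conditions: NaH, THF, 0 °C; then 23, −78 to −20 °C, dark
Reagents that add atoms: none
Why: Z-selective Horner–Wadsworth–Emmons reaction of a diaryl phosphonoacetate; the electron-poor aryloxy groups speed up collapse of the first-formed adduct, so the kinetic Z-enoate should prevail with an aromatic aldehyde. The silyl ether keeps the aldehyde electrophilic.

**Step 12**
Reactants: 24 (1S,3E,7E)-3,7,10,10-tetramethylcycloundeca-3,7-dien-1-yl (2Z)-3-{4-[(tert-butyldimethylsilyl)oxy]phenyl}prop-2-enoate
Product: 25 (1S,3E,7E)-3,7,10,10-tetramethylcycloundeca-3,7-dien-1-yl (2Z)-3-(4-hydroxyphenyl)prop-2-enoate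
Conditions: TBAF, AcOH (1:1), THF, 0 °C, dark
Reagents that add atoms: none
Why: Fluoride cleaves the aryl silyl ether quickly. The acetic acid buffer protonates the phenoxide as it forms, which should suppress Z to E isomerisation through the quinone-methide-like resonance form, and the medium is not acidic enough to attack the ring diene.

## Compound list

1 | 3,3-dimethyloxetane | CC1(C)COC1 | starting material
2 | 1-propynyllithium | [Li]C#CC | starting material
3 | 2,2-dimethylhex-4-yn-1-ol | CC#CCC(C)(C)CO | intermediate
4 | 6-iodo-5,5-dimethylhex-2-yne | CC#CCC(C)(C)CI | intermediate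
5 | (2,2-dimethylhex-4-yn-1-yl)lithium | [Li]CC(C)(C)CC#CC | intermediate
6 | 2-(2,2-dimethylhex-4-yn-1-yl)-4,4,5,5-tetramethyl-1,3,2-dioxaborolane | CC#CCC(C)(C)CB1OC(C)(C)C(C)(C)O1 | intermediate
7 | chlorobis(cyclopentadienyl)[(2E)-5,5-dimethyl-6-(4,4,5,5-tetramethyl-1,3,2-dioxaborolan-2-yl)hex-2-en-2-yl]zirconium | C/C(=C\CC(C)(C)CB1OC(C)(C)C(C)(C)O1)[Zr](Cl)(C2C=CC=C2)C3C=CC=C3 | intermediate
8 | 2-[(4E)-5-iodo-2,2-dimethylhex-4-en-1-yl]-4,4,5,5-tetramethyl-1,3,2-dioxaborolane | C/C(I)=C\CC(C)(C)CB1OC(C)(C)C(C)(C)O1 | intermediate
9 | pent-3-yn-1-ol | CC#CCCO | starting material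
10 | chlorobis(cyclopentadienyl)zirconium alkoxide of (3E)-4-[chlorobis(cyclopentadienyl)zirconio]pent-3-en-1-ol | C/C(=C\CCO[Zr](Cl)(C1C=CC=C1)C1C=CC=C1)[Zr](Cl)(C1C=CC=C1)C1C=CC=C1 | intermediate
11 | (3E)-4-bromopent-3-en-1-ol | C/C(Br)=C\CCO | intermediate
12 | (2E)-2-bromo-5-iodopent-2-ene | C/C(Br)=C\CCI | intermediate
13 | [(3E)-4-bromopent-3-en-1-yl]zinc iodide | C/C(Br)=C\CC[Zn]I | intermediate
14 | 2-[(4E,8E)-9-bromo-2,2,5-trimethyldeca-4,8-dien-1-yl]-4,4,5,5-tetramethyl-1,3,2-dioxaborolane | C/C(Br)=C\CC/C(C)=C/CC(C)(C)CB1OC(C)(C)C(C)(C)O1 | intermediate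
15 | vinylmagnesium bromide | C=C[Mg]Br | starting material
16 | bromomagnesium [(4E,8E)-9-bromo-2,2,5-trimethyldeca-4,8-dien-1-yl](ethenyl)(pinacolato)borate | C/C(Br)=C\CC/C(C)=C/CC(C)(C)C[B-]1(C=C)OC(C)(C)C(C)(C)O1.[Mg+2].[Br-] | intermediate
17 | 2-[(1S,3E,7E)-3,7,10,10-tetramethylcycloundeca-3,7-dien-1-yl]-4,4,5,5-tetramethyl-1,3,2-dioxaborolane | C/C1=C\CC(C)(C)C[C@H](B2OC(C)(C)C(C)(C)O2)C/C(C)=C/CC1 | intermediate
18 | (1S,3E,7E)-3,7,10,10-tetramethylcycloundeca-3,7-dien-1-ol | C/C1=C\CC(C)(C)C[C@H](O)C/C(C)=C/CC1 | intermediate
19 | bromoacetyl bromide | BrCC(=O)Br | starting material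
20 | (1S,3E,7E)-3,7,10,10-tetramethylcycloundeca-3,7-dien-1-yl 2-bromoacetate | C/C1=C\CC(C)(C)C[C@H](OC(=O)CBr)C/C(C)=C/CC1 | intermediate
21 | diphenyl phosphite | O=[PH](Oc1ccccc1)Oc1ccccc1 | starting material
22 | (1S,3E,7E)-3,7,10,10-tetramethylcycloundeca-3,7-dien-1-yl 2-(diphenoxyphosphoryl)acetate | C/C1=C\CC(C)(C)C[C@H](OC(=O)CP(=O)(Oc2ccccc2)Oc2ccccc2)C/C(C)=C/CC1 | intermediate
23 | 4-[(tert-butyldimethylsilyl)oxy]benzaldehyde | CC(C)(C)[Si](C)(C)Oc1ccc(C=O)cc1 | starting material
24 | (1S,3E,7E)-3,7,10,10-tetramethylcycloundeca-3,7-dien-1-yl (2Z)-3-{4-[(tert-butyldimethylsilyl)oxy]phenyl}prop-2-enoate | C/C1=C\CC(C)(C)C[C@H](OC(=O)/C=C\c2ccc(O[Si](C)(C)C(C)(C)C)cc2)C/C(C)=C/CC1 | intermediate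
25 | (1S,3E,7E)-3,7,10,10-tetramethylcycloundeca-3,7-dien-1-yl (2Z)-3-(4-hydroxyphenyl)prop-2-enoate | C/C1=C\CC(C)(C)C[C@H](OC(=O)/C=C\c2ccc(O)cc2)C/C(C)=C/CC1 | target

## Step count and least certain steps

Total step count: 12.
Longest linear sequence: 10 (steps 1, 2, 3, 4, 7, 8, 9, 10, 11, 12). Steps 5 and 6 form the side branch.

**Step 8 (key step, proposed new method).**
- *What may go wrong:*
  - Chain growth between two molecules may outrun ring closure, because the palladacycle on the way to a strained eleven-membered ring forms slowly.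
  - Face selection may erode, because the ligand pocket now has to hold a tethered rather than a free vinyl boronate.
  - Direct transfer of the vinyl group to palladium may end the chain as a diene.
- *Fallback (sets out from 6, 11 and 15, comes back at 17):* the two tasks of the step are separated, and only known reaction types are used.
  - Alcohol 11 is converted with PPh3 and CCl4 into (2E)-2-bromo-5-chloropent-2-ene F1.
  - The known open-chain conjunctive coupling of 6, 15 and F1 under the catalyst of step 8 gives 2-[(3E,6S)-1-chloro-4,8,8-trimethyldodec-3-en-10-yn-6-yl]-4,4,5,5-tetramethyl-1,3,2-dioxaborolane F2.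
  - Hydrozirconation and iodinolysis of the alkyne, as in step 4, give the alkenyl iodide 2-[(3E,6S,10E)-1-chloro-11-iodo-4,8,8-trimethyldodeca-3,10-dien-6-yl]-4,4,5,5-tetramethyl-1,3,2-dioxaborolane F3.
  - Finkelstein exchange (NaI, acetone) gives the diiodide 2-[(3E,6S,10E)-1,11-diiodo-4,8,8-trimethyldodeca-3,10-dien-6-yl]-4,4,5,5-tetramethyl-1,3,2-dioxaborolane F4.
  - Zinc with LiCl inserts into the alkyl C–I bond only and gives the alkylzinc iodide F5.
  - An intramolecular Negishi coupling at high dilution with PdCl2(dppf) closes the ring at C11–C1 to give 17, which is oxidised as in step 8.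

**Step 7.**
- *What may go wrong:* oxidative addition into the C–Br bond of 13 or 14 may compete with the C–I bond of 8, so that the zinc reagent couples with itself or with the product.
- *Fallback (sets out from 9 and 8, comes back at 14):* the bromide is introduced only after the coupling.
  - 9 gives 5-iodopent-2-yne F6 (PPh3, imidazole, I2).
  - Zinc insertion gives pent-3-yn-1-ylzinc iodide F7.
  - Negishi coupling with 8 gives 2-[(4E)-2,2,5-trimethyldec-4-en-8-yn-1-yl]-4,4,5,5-tetramethyl-1,3,2-dioxaborolane F8.
  - Hydrozirconation and brominolysis of F8, as in step 5, give 14.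

**Step 1.**
- *What may go wrong:* the opening at the neopentyl CH2 may be slow, so that cationic oligomerisation of the activated oxetane and decay of the acetylide–BF3 pair take over.
- *Fallback (sets out from 2, comes back at 3):* the quaternary centre becomes the nucleophile instead of the neighbour of the electrophile.
  - 2 and paraformaldehyde give but-2-yn-1-ol F9.
  - PBr3 gives 1-bromobut-2-yne F10.
  - The lithium enolate of ethyl isobutyrate (LDA, THF, −78 °C) is alkylated with F10 to ethyl 2,2-dimethylhex-4-ynoate F11.
  - LiAlH4 reduces F11 to 3.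

**Step 11.**
- *What may go wrong:* the adducts may equilibrate on warming, which the bulky ester would make more likely, and Z-selectivity would then be lost.
- *Fallback (sets out from 18, comes back at 24):* the Z olefin is made by syn addition of hydrogen instead of olefination.
  - 18 is esterified with propiolic acid (DCC, catalytic DMAP, −20 °C) to (1S,3E,7E)-3,7,10,10-tetramethylcycloundeca-3,7-dien-1-yl prop-2-ynoate F12.
  - Sonogashira coupling with tert-butyl(4-iodophenoxy)dimethylsilane (PdCl2(PPh3)2, CuI, Et3N) gives (1S,3E,7E)-3,7,10,10-tetramethylcycloundeca-3,7-dien-1-yl 3-{4-[(tert-butyldimethylsilyl)oxy]phenyl}prop-2-ynoate F13.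
  - Semihydrogenation over Pd on CaCO3 poisoned with Pb(OAc)2 and quinoline gives 24. The trisubstituted ring olefins should not react under these conditions.

## Further compounds

F1 | step 8 | (2E)-2-bromo-5-chloropent-2-ene | C/C(Br)=C\CCCl
F2 | step 8 | 2-[(3E,6S)-1-chloro-4,8,8-trimethyldodec-3-en-10-yn-6-yl]-4,4,5,5-tetramethyl-1,3,2-dioxaborolane | CC#CCC(C)(C)C[C@H](B1OC(C)(C)C(C)(C)O1)C/C(C)=C/CCCl
F3 | step 8 | 2-[(3E,6S,10E)-1-chloro-11-iodo-4,8,8-trimethyldodeca-3,10-dien-6-yl]-4,4,5,5-tetramethyl-1,3,2-dioxaborolane | C/C(I)=C\CC(C)(C)C[C@H](B1OC(C)(C)C(C)(C)O1)C/C(C)=C/CCCl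
F4 | step 8 | 2-[(3E,6S,10E)-1,11-diiodo-4,8,8-trimethyldodeca-3,10-dien-6-yl]-4,4,5,5-tetramethyl-1,3,2-dioxaborolane | C/C(I)=C\CC(C)(C)C[C@H](B1OC(C)(C)C(C)(C)O1)C/C(C)=C/CCI
F5 | step 8 | [(3E,6S,10E)-11-iodo-4,8,8-trimethyl-6-(4,4,5,5-tetramethyl-1,3,2-dioxaborolan-2-yl)dodeca-3,10-dien-1-yl]zinc iodide | C/C(I)=C\CC(C)(C)C[C@H](B1OC(C)(C)C(C)(C)O1)C/C(C)=C/CC[Zn]I
F6 | step 7 | 5-iodopent-2-yne | CC#CCCI
F7 | step 7 | pent-3-yn-1-ylzinc iodide | CC#CCC[Zn]I
F8 | step 7 | 2-[(4E)-2,2,5-trimethyldec-4-en-8-yn-1-yl]-4,4,5,5-tetramethyl-1,3,2-dioxaborolane | CC#CCC/C(C)=C/CC(C)(C)CB1OC(C)(C)C(C)(C)O1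
F9 | step 1 | but-2-yn-1-ol | CC#CCO
F10 | step 1 | 1-bromobut-2-yne | CC#CCBr
F11 | step 1 | ethyl 2,2-dimethylhex-4-ynoate | CCOC(=O)C(C)(C)CC#CC
F12 | step 11 | (1S,3E,7E)-3,7,10,10-tetramethylcycloundeca-3,7-dien-1-yl prop-2-ynoate | C/C1=C\CC(C)(C)C[C@H](OC(=O)C#C)C/C(C)=C/CC1
F13 | step 11 | (1S,3E,7E)-3,7,10,10-tetramethylcycloundeca-3,7-dien-1-yl 3-{4-[(tert-butyldimethylsilyl)oxy]phenyl}prop-2-ynoate | C/C1=C\CC(C)(C)C[C@H](OC(=O)C#Cc2ccc(O[Si](C)(C)C(C)(C)C)cc2)C/C(C)=C/CC1
A1 | alternative 1 | (4R,8E)-2,6,6,9-tetramethyltrideca-1,8,12-trien-4-ol | C=CCC/C(C)=C/CC(C)(C)C[C@H](O)CC(C)=C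
A2 | alternative 2 | (6E,10E)-12-chloro-2-(1-ethoxyethoxy)-4,4,7,11-tetramethyldodeca-6,10-dienenitrile | CCOC(C)OC(C#N)CC(C)(C)C/C=C(C)/CC/C=C(C)/CCl
A3 | alternative 2 | (3E,7E)-3,7,10,10-tetramethylcycloundeca-3,7-dien-1-one | C/C1=C\CC(C)(C)CC(=O)C/C(C)=C/CC1
A4 | alternative 3 | 1-[(2E,6E)-7-iodo-2,6-dimethylhepta-2,6-dien-1-yl]-3,3-dimethylcyclobutan-1-ol | OC1(C/C(C)=C/CC/C(C)=C/I)CC(C)(C)C1
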